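The cyclohexene ring (C1 quaternary carbon, C2, C3=C4, C5 bearing isopropenyl, C6; C7 = the OCH2 carbon on C2) is disconnected at C1–CH3 and C2–C7. Both bonds, and both adjacent stereocentres, are made in one flask: lithium dimethylcuprate adds to a (5S)-3-alkyl-5-isopropenylcyclohex-2-enone and the enolate is captured by formaldehyde. The step exploits the fact that the C1 methyl is trans to both the C5 isopropenyl group and the C7 arm, so the one catalytically made centre, C5, relays to C1 and then C2. The precursor carries the future acid chain as a dioxolane-masked propanal, orthogonal to the C7 silyl ether used afterwards.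

Key step: step 5

Remark: atom labels C1–C7 in the Why lines follow the target numbering above; locants inside compound names are IUPAC locants.
Assumption: in step 1 (R)-BINAP is taken to transfer the alkenyl group with the same facial sense as in aryl transfer to cyclohex-2-en-1-one, which corresponds to the R ketone; if the sense proved opposite, (S)-BINAP would be used.

Step 1
Reactants: 1 cyclohex-2-en-1-one; 2 potassium trifluoro(prop-1-en-2-yl)borate
Product: 3 (3R)-3-(prop-1-en-2-yl)cyclohexan-1-one
Conditions: [Rh(cod)2]BF4 (3 mol%), (R)-BINAP (3.3 mol%), toluene/H2O (10:1), 105 °C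
Reagents that add atoms: none
Why: Hayashi–Miyaura rhodium-catalysed asymmetric conjugate addition, in which the isopropenylrhodium–BINAP species inserts one enantioface of the enone, so the ligand sets the future C5 centre as R before water releases the ketone.

Step 2
Reactants: 3 (3R)-3-(prop-1-en-2-yl)cyclohexan-1-one
Product: 5 (5R)-5-(prop-1-en-2-yl)cyclohex-2-en-1-one, via silyl enol ether 4 (not isolated)
Conditions: LiN(i-Pr)2, Me3SiCl (in situ quench), THF, −78 °C; then Pd(OAc)2 (1.05 equiv), MeCN, rt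
Reagents that add atoms: none
Why: Kinetic deprotonation with in situ silylation should take the α-methylene remote from the isopropenyl-bearing carbon, and Saegusa–Ito oxidation of that silyl enol ether (palladium enolate, β-hydride elimination) then places the double bond on that side without touching the non-enolisable stereocentre.

Step 3
Reactants: 5 (5R)-5-(prop-1-en-2-yl)cyclohex-2-en-1-one; 6 2-(2-bromoethyl)-1,3-dioxolane
Product: 8 (5R)-1-[2-(1,3-dioxolan-2-yl)ethyl]-5-(prop-1-en-2-yl)cyclohex-2-en-1-ol (both C1 epimers), via Grignard reagent 7 (not isolated)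
Conditions: Mg, THF, 25 °C; then CeCl3 and 5, THF, −78 °C
Reagents that add atoms: none
Why: Grignard formation and cerium-mediated 1,2-addition to the enone carbonyl, which suppresses enolisation and conjugate addition; the carbinol centre forms as a mixture that is erased in step 4.

Step 4
Reactants: 8 (5R)-1-[2-(1,3-dioxolan-2-yl)ethyl]-5-(prop-1-en-2-yl)cyclohex-2-en-1-ol
Product: 9 (5S)-3-[2-(1,3-dioxolan-2-yl)ethyl]-5-(prop-1-en-2-yl)cyclohex-2-en-1-one
Conditions: [C5H5NH][CrO3Cl] (pyridinium chlorochromate, 2.5 equiv), 4 Å molecular sieves, CH2Cl2, rt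
Reagents that add atoms: pyridinium chlorochromate, [O-][Cr](=O)(=O)Cl.c1cc[nH+]cc1
Why: Babler–Dauben oxidative transposition, in which the tertiary allylic chromate ester undergoes a [3,3] shift and is oxidised to the transposed enone, leaving the chain on the β-carbon while the anhydrous medium spares the acetal and C5.

Step 5
Reactants: 9 (5S)-3-[2-(1,3-dioxolan-2-yl)ethyl]-5-(prop-1-en-2-yl)cyclohex-2-en-1-one; 10 formaldehyde (monomer, from cracking paraformaldehyde)
Product: 12 (2S,3R,5S)-3-[2-(1,3-dioxolan-2-yl)ethyl]-2-(hydroxymethyl)-3-methyl-5-(prop-1-en-2-yl)cyclohexan-1-one, via lithium enolate 11 (not isolated)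
Conditions: Me2CuLi (1.5 equiv, from CuI and MeLi), Et2O, −40 to 0 °C; then CH2O (gas, excess), THF, −78 °C; cold pH 7 buffer
Reagents that add atoms: lithium dimethylcuprate, [Li+].C[Cu-]C
Why: Tandem cuprate conjugate addition and aldol capture of the enolate (three-component coupling), a known sequence for cyclohexenones: the cuprate forms a π-complex with the enone, bonds CH3 to the β-carbon (C1) through a cuprate–enolate adduct and reductive elimination, and leaves regiodefined lithium enolate 11, which adds to monomeric formaldehyde at C2. No ring is closed. C1 is set by C5: with the isopropenyl group pseudo-equatorial on the enone half-chair, methyl enters axially through a chair-like transition state on the face anti to it, so CH3 ends trans and the chain cis to isopropenyl. C2 is set by the new axial C1 methyl: formaldehyde approaches the enolate axially on the opposite face, placing the hydroxymethyl group trans to that methyl. The step needs facial selectivity twice and an enolate that does not equilibrate; the equatorial C5 group locks the conformation for both additions, and aprotic capture at low temperature with a cold buffered quench should prevent proton transfer, retro-aldol loss of formaldehyde and epimerisation of the kinetically formed C2 centre.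

Step 6
Reactants: 12 (2S,3R,5S)-3-[2-(1,3-dioxolan-2-yl)ethyl]-2-(hydroxymethyl)-3-methyl-5-(prop-1-en-2-yl)cyclohexan-1-one
Product: 13 (2S,3R,5S)-2-{[(tert-butyldimethylsilyl)oxy]methyl}-3-[2-(1,3-dioxolan-2-yl)ethyl]-3-methyl-5-(prop-1-en-2-yl)cyclohexan-1-one
Conditions: t-BuMe2SiCl, imidazole, DMF, 0 °C to rt
Reagents that add atoms: tert-butyldimethylsilyl chloride, CC(C)(C)[Si](C)(C)Cl
Why: Silyl ether formation at the primary alcohol with imidazole, a base too weak to enolise the ketone, so retro-aldol, dehydration and C2 epimerisation should be avoided.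

Step 7
Reactants: 13 (2S,3R,5S)-2-{[(tert-butyldimethylsilyl)oxy]methyl}-3-[2-(1,3-dioxolan-2-yl)ethyl]-3-methyl-5-(prop-1-en-2-yl)cyclohexan-1-one
Product: 15 (3S,5R,6S)-6-{[(tert-butyldimethylsilyl)oxy]methyl}-5-[2-(1,3-dioxolan-2-yl)ethyl]-5-methyl-3-(prop-1-en-2-yl)cyclohex-1-en-1-yl trifluoromethanesulfonate, via potassium enolate 14 (not isolated)
Conditions: KN(SiMe3)2, THF, −78 °C; then Comins reagent, −78 °C
Reagents that add atoms: N-(5-chloropyridin-2-yl)-1,1,1-trifluoro-N-[(trifluoromethyl)sulfonyl]methanesulfonamide (Comins reagent), O=S(=O)(N(c1ccc(Cl)cn1)S(=O)(=O)C(F)(F)F)C(F)(F)F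
Why: Kinetic enolate formation and O-triflation, in which the hindered amide removes a C4 methylene proton in preference to the tertiary C2–H next to the quaternary carbon, so the C3=C4 enol triflate forms, C2 keeps its configuration and the β-silyloxy group is not eliminated.

Step 8
Reactants: 15 (3S,5R,6S)-6-{[(tert-butyldimethylsilyl)oxy]methyl}-5-[2-(1,3-dioxolan-2-yl)ethyl]-5-methyl-3-(prop-1-en-2-yl)cyclohex-1-en-1-yl trifluoromethanesulfonate
Product: 16 tert-butyl({(1R,4S,6R)-6-[2-(1,3-dioxolan-2-yl)ethyl]-2,6-dimethyl-4-(prop-1-en-2-yl)cyclohex-2-en-1-yl}methoxy)dimethylsilane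
Conditions: MeMgBr, Fe(acac)3 (10 mol%), THF/NMP, −30 to 0 °C
Reagents that add atoms: methylmagnesium bromide, C[Mg]Br
Why: Iron-catalysed Kumada-type cross-coupling of an alkenyl triflate with a methyl Grignard reagent replaces OTf by CH3 with the double bond fixed at C3=C4, while silyl ether, acetal and isolated alkenes are inert at low temperature.

Step 9
Reactants: 16 tert-butyl({(1R,4S,6R)-6-[2-(1,3-dioxolan-2-yl)ethyl]-2,6-dimethyl-4-(prop-1-en-2-yl)cyclohex-2-en-1-yl}methoxy)dimethylsilane
Product: 17 {(1R,4S,6R)-6-[2-(1,3-dioxolan-2-yl)ethyl]-2,6-dimethyl-4-(prop-1-en-2-yl)cyclohex-2-en-1-yl}methanol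
Conditions: Bu4NF, THF, rt
Reagents that add atoms: none
Why: Fluoride-mediated desilylation driven by Si–F bond formation frees the C7 alcohol, and the acetal is inert to fluoride, so the chain stays masked.

Step 10
Reactants: 17 {(1R,4S,6R)-6-[2-(1,3-dioxolan-2-yl)ethyl]-2,6-dimethyl-4-(prop-1-en-2-yl)cyclohex-2-en-1-yl}methanol; 18 umbelliferone (7-hydroxy-2H-chromen-2-one)
Product: 19 7-({(1R,4S,6R)-6-[2-(1,3-dioxolan-2-yl)ethyl]-2,6-dimethyl-4-(prop-1-en-2-yl)cyclohex-2-en-1-yl}methoxy)-2H-chromen-2-one
Conditions: PPh3, diisopropyl azodicarboxylate, THF, 0 °C to rt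
Reagents that add atoms: none
Why: Mitsunobu etherification, in which the primary C7 alcohol is activated as an alkoxyphosphonium ion and displaced by the acidic phenol of 18 in an SN2 step at a carbon that is not a stereocentre.

Step 11
Reactants: 19 7-({(1R,4S,6R)-6-[2-(1,3-dioxolan-2-yl)ethyl]-2,6-dimethyl-4-(prop-1-en-2-yl)cyclohex-2-en-1-yl}methoxy)-2H-chromen-2-one
Product: 20 3-[(1R,2R,5S)-1,3-dimethyl-2-{[(2-oxo-2H-chromen-7-yl)oxy]methyl}-5-(prop-1-en-2-yl)cyclohex-3-en-1-yl]propanal
Conditions: 1 M HCl (aq), THF, rt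
Reagents that add atoms: water, O
Why: Acid-catalysed acetal hydrolysis through the oxocarbenium ion unmasks the aldehyde, and dilute acid at room temperature should leave the aryl ether, the lactone and both alkenes untouched.

Step 12
Reactants: 20 3-[(1R,2R,5S)-1,3-dimethyl-2-{[(2-oxo-2H-chromen-7-yl)oxy]methyl}-5-(prop-1-en-2-yl)cyclohex-3-en-1-yl]propanal
Product: 21 3-[(1R,2R,5S)-1,3-dimethyl-2-{[(2-oxo-2H-chromen-7-yl)oxy]methyl}-5-(prop-1-en-2-yl)cyclohex-3-en-1-yl]propanoic acid (CNP0301632.1)
Conditions: NaClO2, NaH2PO4, 2-methylbut-2-ene, t-BuOH/H2O, 0 °C to rt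
Reagents that add atoms: sodium chlorite, [Na+].[O-]Cl=O
Why: Pinnick chlorite oxidation converts the aldehyde to the carboxylic acid, with 2-methylbut-2-ene scavenging hypochlorous acid so that the alkenes and the arene are not chlorinated.

Compound list
1 | cyclohex-2-en-1-one | O=C1C=CCCC1 | starting material
2 | potassium trifluoro(prop-1-en-2-yl)borate | [K+].C=C(C)[B-](F)(F)F | starting material
3 | (3R)-3-(prop-1-en-2-yl)cyclohexan-1-one | C=C(C)[C@H]1CC(=O)CCC1 | intermediate
4 | trimethyl{[(5R)-5-(prop-1-en-2-yl)cyclohex-1-en-1-yl]oxy}silane | C=C(C)[C@H]1CC(O[Si](C)(C)C)=CCC1 | intermediate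
5 | (5R)-5-(prop-1-en-2-yl)cyclohex-2-en-1-one | C=C(C)[C@H]1CC(=O)C=CC1 | intermediate
6 | 2-(2-bromoethyl)-1,3-dioxolane | BrCCC1OCCO1 | starting material
7 | [2-(1,3-dioxolan-2-yl)ethyl]magnesium bromide | Br[Mg]CCC1OCCO1 | intermediate
8 | (5R)-1-[2-(1,3-dioxolan-2-yl)ethyl]-5-(prop-1-en-2-yl)cyclohex-2-en-1-ol (both C1 epimers) | C=C(C)[C@H]1CC(O)(CCC2OCCO2)C=CC1 | intermediate
9 | (5S)-3-[2-(1,3-dioxolan-2-yl)ethyl]-5-(prop-1-en-2-yl)cyclohex-2-en-1-one | C=C(C)[C@@H]1CC(=O)C=C(CCC2OCCO2)C1 | intermediate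
10 | formaldehyde | C=O | starting material
11 | lithium (3R,5S)-3-[2-(1,3-dioxolan-2-yl)ethyl]-3-methyl-5-(prop-1-en-2-yl)cyclohex-1-en-1-olate | [Li+].C=C(C)[C@@H]1CC([O-])=C[C@](C)(CCC2OCCO2)C1 | intermediate
12 | (2S,3R,5S)-3-[2-(1,3-dioxolan-2-yl)ethyl]-2-(hydroxymethyl)-3-methyl-5-(prop-1-en-2-yl)cyclohexan-1-one | C=C(C)[C@@H]1CC(=O)[C@H](CO)[C@](C)(CCC2OCCO2)C1 | intermediate
13 | (2S,3R,5S)-2-{[(tert-butyldimethylsilyl)oxy]methyl}-3-[2-(1,3-dioxolan-2-yl)ethyl]-3-methyl-5-(prop-1-en-2-yl)cyclohexan-1-one | C=C(C)[C@@H]1CC(=O)[C@H](CO[Si](C)(C)C(C)(C)C)[C@](C)(CCC2OCCO2)C1 | intermediate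
14 | potassium (3S,5R,6S)-6-{[(tert-butyldimethylsilyl)oxy]methyl}-5-[2-(1,3-dioxolan-2-yl)ethyl]-5-methyl-3-(prop-1-en-2-yl)cyclohex-1-en-1-olate | [K+].C=C(C)[C@@H]1C=C([O-])[C@H](CO[Si](C)(C)C(C)(C)C)[C@](C)(CCC2OCCO2)C1 | intermediate
15 | (3S,5R,6S)-6-{[(tert-butyldimethylsilyl)oxy]methyl}-5-[2-(1,3-dioxolan-2-yl)ethyl]-5-methyl-3-(prop-1-en-2-yl)cyclohex-1-en-1-yl trifluoromethanesulfonate | C=C(C)[C@@H]1C=C(OS(=O)(=O)C(F)(F)F)[C@H](CO[Si](C)(C)C(C)(C)C)[C@](C)(CCC2OCCO2)C1 | intermediate
16 | tert-butyl({(1R,4S,6R)-6-[2-(1,3-dioxolan-2-yl)ethyl]-2,6-dimethyl-4-(prop-1-en-2-yl)cyclohex-2-en-1-yl}methoxy)dimethylsilane | C=C(C)[C@@H]1C=C(C)[C@H](CO[Si](C)(C)C(C)(C)C)[C@](C)(CCC2OCCO2)C1 | intermediate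
17 | {(1R,4S,6R)-6-[2-(1,3-dioxolan-2-yl)ethyl]-2,6-dimethyl-4-(prop-1-en-2-yl)cyclohex-2-en-1-yl}methanol | C=C(C)[C@@H]1C=C(C)[C@H](CO)[C@](C)(CCC2OCCO2)C1 | intermediate
18 | umbelliferone (7-hydroxy-2H-chromen-2-one) | O=c1ccc2ccc(O)cc2o1 | starting material
19 | 7-({(1R,4S,6R)-6-[2-(1,3-dioxolan-2-yl)ethyl]-2,6-dimethyl-4-(prop-1-en-2-yl)cyclohex-2-en-1-yl}methoxy)-2H-chromen-2-one | C=C(C)[C@@H]1C=C(C)[C@H](COc2ccc3ccc(=O)oc3c2)[C@](C)(CCC4OCCO4)C1 | intermediate
20 | 3-[(1R,2R,5S)-1,3-dimethyl-2-{[(2-oxo-2H-chromen-7-yl)oxy]methyl}-5-(prop-1-en-2-yl)cyclohex-3-en-1-yl]propanal | C=C(C)[C@@H]1C=C(C)[C@H](COc2ccc3ccc(=O)oc3c2)[C@](C)(CCC=O)C1 | intermediate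
21 | 3-[(1R,2R,5S)-1,3-dimethyl-2-{[(2-oxo-2H-chromen-7-yl)oxy]methyl}-5-(prop-1-en-2-yl)cyclohex-3-en-1-yl]propanoic acid | C=C(C)[C@@H]1C=C(C)[C@H](COc2ccc3ccc(=O)oc3c2)[C@](C)(CCC(=O)O)C1 | target

Total steps: 12. Longest linear sequence: 12 steps (1 to 21).

Steps most likely to fail

Step 5. The conjugate addition at the fully substituted β-carbon may be slow, the enolate may exchange protons or scramble before the aldol, hydroxymethylation may occur more than once, and the aldol may revert or epimerise at C2 during work-up. The fallback separates the two bond formations. From 9, the cuprate addition would be run with Me3SiCl in THF at −78 °C and stopped at the trimethylsilyl enol ether F1, which can be isolated and its C1 configuration checked. MeLi in THF at 0 °C would then regenerate copper-free lithium enolate 11 (optionally transmetallated with ZnCl2) for reaction with monomeric formaldehyde at −78 °C, returning to 12.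

Step 2. Deprotonation may occur partly on the carbonyl side next to the isopropenyl-bearing carbon, giving the conjugated regioisomeric enone, and the oxidation may run on toward a phenol. The fallback fixes the site of unsaturation by thermodynamic control. From 3, NaH and diallyl carbonate in refluxing THF (equilibrating Claisen conditions) should acylate the less hindered α-carbon to give the allyl β-keto ester F2. Palladium-catalysed decarboxylation–dehydrogenation (Pd(OAc)2, 1,2-bis(diphenylphosphino)ethane, MeCN, reflux) then forms the palladium enolate only at that carbon, and β-hydride elimination returns to 5.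

Step 10. Displacement at the β-branched C7 carbon, flanked by a tertiary and a quaternary centre, may be slow enough for alkylation of the hydrazide anion or elimination to compete. The fallback replaces the redox condensation by a two-stage Williamson etherification. From 17, MsCl and Et3N in CH2Cl2 at 0 °C would give the methanesulfonate F3, which is displaced by the caesium salt of 18 (Cs2CO3, DMF, 70 °C), returning to 19.

Further compounds
F1 | step 5 | trimethyl({(3R,5S)-3-[2-(1,3-dioxolan-2-yl)ethyl]-3-methyl-5-(prop-1-en-2-yl)cyclohex-1-en-1-yl}oxy)silane | C=C(C)[C@@H]1CC(O[Si](C)(C)C)=C[C@](C)(CCC2OCCO2)C1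
F2 | step 2 | allyl (4R)-2-oxo-4-(prop-1-en-2-yl)cyclohexane-1-carboxylate (C1 epimers) | C=C(C)[C@H]1CC(=O)C(C(=O)OCC=C)CC1
F3 | step 10 | {(1R,4S,6R)-6-[2-(1,3-dioxolan-2-yl)ethyl]-2,6-dimethyl-4-(prop-1-en-2-yl)cyclohex-2-en-1-yl}methyl methanesulfonate | C=C(C)[C@@H]1C=C(C)[C@H](COS(C)(=O)=O)[C@](C)(CCC2OCCO2)C1
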